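**Plan**

- Numbering: C1 is the methine on ring A (acylphloroglucinol) and ring C (phenol), C2 and C3 are the two CHMe carbons, C4 is the CH2 on ring D (phenol); ring B is the 4-methoxyphenyl of the acyl chain.
- Cuts, last to first: ring A–C(=O) (Hoesch acylation), C1–H (hydride onto the ring C quinone methide), C1–ring A (aryl-metal onto a C1 ketone), then C1–C2 and C3–C4 in one operation.
- Enabling feature: C2 and C3 with their methyl carbons are the β-carbon (C4), α-carbon (C3), acetal carbon (C5) and carbonyl carbon (C2) of a trans-3,4-disubstituted 5-alkoxybutyrolactone, and C1 is a ketone-level (dithiane) carbon.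
- Forward: the chain is joined on the (5S)-menthyloxybutenolide by conjugate addition of the lithiated ring C dithiane and benzylation with the ring D bromide (no ring forms). The lactone and acetal carbons are then reduced to the two methyls, the C1 ketone is unmasked, ring A is added, C1 is reduced, and ring A is debenzylated and acylated.
- Stereochemistry: (+)-menthol fixes the (5S) acetal; the acetal sets C2 (anti addition), C2 sets C3 (anti alkylation), and C2 sets C1 through allylic 1,3-strain in the quinone methide reduction.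

Key step: step 6

Remark: the tertiary carbinol of step 12 is carried as a mixture of C1 epimers because C1 becomes trigonal again in step 13; 4-(benzyloxy)benzyl alcohol, 1,3,5-tris(benzyloxy)benzene and 3-(4-methoxyphenyl)propanenitrile are taken as purchasable.

**Route**

Step 1
Reactants: 1 furfural
Product: 3 racemic 5-hydroxyfuran-2(5H)-one, via furan endoperoxide 2 (not isolated)
Conditions: O2, rose bengal (cat.), visible light, MeOH, rt
Reagents that add atoms: oxygen, O=O
Why: Dye-sensitised photooxygenation, in which singlet oxygen adds [4+2] across the furan and methanolysis of the endoperoxide expels the formyl carbon, leaving the γ-hydroxybutenolide as a labile racemic hemiacetal.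

Step 2
Reactants: 3 racemic 5-hydroxyfuran-2(5H)-one; 4 (+)-menthol
Product: 5 (5S)-5-[(1S,2R,5S)-menthyloxy]furan-2(5H)-one
Conditions: TsOH (cat.), toluene, reflux, Dean–Stark; crystallisation from petroleum ether, −20 °C; mother liquor re-equilibrated with TsOH and recrystallised
Reagents that add atoms: none
Why: Acid-catalysed acetalisation of the cyclic hemiacetal gives both C5 epimers, which interconvert under acid, so crystallisation should drain the mixture into the less soluble (5S) epimer (crystallisation-induced diastereomer transformation with (+)-menthol as the auxiliary).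

Step 3
Reactants: 6 4-hydroxybenzaldehyde; 7 propane-1,3-dithiol
Product: 8 2-(4-hydroxyphenyl)-1,3-dithiane
Conditions: BF3·OEt2 (cat.), CH2Cl2/THF, 0 °C → rt
Reagents that add atoms: none
Why: Lewis-acid-catalysed dithioacetalisation of an aromatic aldehyde, which installs the acyl-anion handle at the future C1.

Step 4
Reactants: 8 2-(4-hydroxyphenyl)-1,3-dithiane
Product: 9 2-[4-(triisopropylsilyloxy)phenyl]-1,3-dithiane
Conditions: TIPSCl, imidazole, DMF, rt
Reagents that add atoms: triisopropylsilyl chloride, CC(C)[Si](Cl)(C(C)C)C(C)C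
Why: Imidazole-mediated silylation of a phenol; the TIPS ether should withstand the organolithium and hydride steps and is the one phenol protecting group that fluoride removes later, which singles out ring C.

Step 5
Reactants: 10 4-(benzyloxy)benzyl alcohol
Product: 11 4-(benzyloxy)benzyl bromide
Conditions: PBr3, Et2O, 0 °C; used freshly prepared
Reagents that add atoms: phosphorus tribromide, BrP(Br)Br
Why: Conversion of a benzylic alcohol into its bromide by SN2 displacement on the phosphite ester, giving the electrophile for the C3–C4 bond.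

Step 6
Reactants: 9 2-[4-(triisopropylsilyloxy)phenyl]-1,3-dithiane; 5 (5S)-5-[(1S,2R,5S)-menthyloxy]furan-2(5H)-one; 11 4-(benzyloxy)benzyl bromide
Product: 14 (3S,4S,5S)-3-[4-(benzyloxy)benzyl]-5-[(1S,2R,5S)-menthyloxy]-4-{2-[4-(triisopropylsilyloxy)phenyl]-1,3-dithian-2-yl}dihydrofuran-2(3H)-one, via lithiated dithiane 12 (not isolated), via lithium enolate 13 (not isolated)
Conditions: n-BuLi, THF, −78 → −20 °C; then 5, −78 °C; then 11, DMPU, −78 → −20 °C; aq NH4Cl
Reagents that add atoms: none
Why: n-BuLi deprotonates the dithiane to the sulfur-stabilised benzylic carbanion 12 (an acyl-anion equivalent for C1), which adds in Michael fashion to the β-carbon of butenolide 5 to give lithium enolate 13, and 13 is C-alkylated by bromide 11 in an SN2 step, so that C1–C2 and C3–C4 form in one flask. The closest known reaction type is the tandem conjugate addition–enolate benzylation of lithiated 2-aryl-1,3-dithianes on 5-alkoxyfuran-2(5H)-ones, the standard entry to trans-2,3-dibenzylbutyrolactone lignans. No ring is closed; the acetal-lactone serves only as the stereochemical template. The lactone C4 centre (C2 of the target) is controlled by the (5S) acetal carbon, the carbanion entering anti to the menthyloxy group, and the lactone C3 centre (C3 of the target) is controlled by the new C4 substituent, the bromide approaching the enolate face anti to the bulky aryl-dithianyl group, which should give the all-trans lactone. The step needs 1,4- instead of 1,2-addition, which the soft delocalised aryl-dithianyl anion secures, and clean mono-C-benzylation, which the reactive benzylic bromide with DMPU at low temperature secures.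

Step 7
Reactants: 14 the all-trans lactone acetal
Product: 15 (2S,3S)-2-[4-(benzyloxy)benzyl]-3-{2-[4-(triisopropylsilyloxy)phenyl]-1,3-dithian-2-yl}butane-1,4-diol
Conditions: LiAlH4, THF, 0 °C → rt; aqueous NaOH work-up
Reagents that add atoms: none
Why: Hydride reduction of the lactone carbonyl releases a hemiacetal that collapses to an aldehyde with loss of menthoxide and is reduced in turn, so both latent methyl carbons arrive as CH2OH while the dithiane and both stereocentres are untouched.

Step 8
Reactants: 15 the 1,4-diol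
Product: 16 (2S,3S)-2-[4-(benzyloxy)benzyl]-3-{2-[4-(triisopropylsilyloxy)phenyl]-1,3-dithian-2-yl}butane-1,4-diyl dimethanesulfonate
Conditions: MsCl (excess), Et3N, CH2Cl2, 0 °C
Reagents that add atoms: methanesulfonyl chloride, CS(=O)(=O)Cl
Why: Sulfonylation of two primary alcohols, run cold with excess reagent so that bis-mesylation outruns cyclisation of a mono-mesylate to the tetrahydrofuran.

Step 9
Reactants: 16 the dimesylate
Product: 17 2-{(2R,3S)-4-[4-(benzyloxy)phenyl]-3-methylbutan-2-yl}-2-[4-(triisopropylsilyloxy)phenyl]-1,3-dithiane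
Conditions: LiEt3BH, THF, 0 °C → rt
Reagents that add atoms: none
Why: SN2 hydride displacement of primary mesylates turns both CH2OMs groups into methyls without touching the stereocentres, the dithiane keeps C1 masked, and the low temperature disfavours participation by sulfur.

Step 10
Reactants: 17 the dimethyl dithiane
Product: 18 (2R,3S)-4-[4-(benzyloxy)phenyl]-2,3-dimethyl-1-[4-(triisopropylsilyloxy)phenyl]butan-1-one
Conditions: MeI, CaCO3, MeCN/H2O (9:1), 45 °C
Reagents that add atoms: water, O
Why: Alkylative dithiane hydrolysis (S-methylation, opening to the thionium ion, hydrolysis) under CaCO3 buffering unmasks the C1 ketone without acid or base strong enough to enolise it, so C2 should keep its configuration.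

Step 11
Reactants: 19 1,3,5-tris(benzyloxy)benzene
Product: 20 2-bromo-1,3,5-tris(benzyloxy)benzene
Conditions: NBS (1.0 equiv), CH2Cl2, −78 → 0 °C
Reagents that add atoms: N-bromosuccinimide, O=C1CCC(=O)N1Br
Why: Electrophilic aromatic monobromination of a symmetrical, strongly activated trialkoxybenzene with one equivalent of reagent at low temperature.

Step 12
Reactants: 20 2-bromo-1,3,5-tris(benzyloxy)benzene; 18 the C1 ketone
Product: 23 (2R,3S)-4-[4-(benzyloxy)phenyl]-2,3-dimethyl-1-[2,4,6-tris(benzyloxy)phenyl]-1-[4-(triisopropylsilyloxy)phenyl]butan-1-ol, via aryllithium 21 (not isolated), via arylcerium dichloride 22 (not isolated)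
Conditions: 20, n-BuLi, THF, −78 °C; CeCl3 (anhydrous), THF, −78 °C; then 18, −78 → −20 °C; aq NH4Cl; chromatography on Et3N-deactivated silica
Reagents that add atoms: none
Why: Bromine–lithium exchange and transmetalation to cerium give a weakly basic aryl nucleophile that adds 1,2 to the enolisable α-branched aryl ketone (organocerium carbonyl addition), so C2 should not epimerise, and the carbinol carbon, formed as an epimer mixture, is of no consequence because it becomes trigonal in step 13.

Step 13
Reactants: 23 the tertiary carbinol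
Product: 26 4-{(1R,2R,3S)-4-[4-(benzyloxy)phenyl]-2,3-dimethyl-1-[2,4,6-tris(benzyloxy)phenyl]butyl}phenol, via phenol carbinol 24 (not isolated), via ring C quinone methide 25 (not isolated)
Conditions: TBAF, THF, 0 °C; then NaBH4 (excess), EtOH, 0 °C → 40 °C; minor C1 epimer removed by chromatography
Reagents that add atoms: none
Why: Fluoride frees the ring C phenoxide, which expels the tertiary benzylic hydroxide to give the ring C p-quinone methide 25 (the fully benzylated ring A cannot form a quinone methide of its own), and borohydride adds 1,6 to C1 as in the known borohydride hydrogenolysis of p-hydroxybenzylic alcohols; allylic 1,3-strain with the quinoid ortho-hydrogen holds C2–H in the plane of the exocyclic double bond while ring A is twisted out of it, so hydride should enter on the face of the C2 methyl, anti to the C3 branch, which gives the (1R) centre.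

Step 14
Reactants: 26 the ring C phenol tetrabenzyl ether
Product: 27 2-[(1R,2R,3S)-1,4-bis(4-hydroxyphenyl)-2,3-dimethylbutyl]benzene-1,3,5-triol
Conditions: H2 (1 atm), 10% Pd/C, EtOAc/MeOH, rt; work-up under argon
Reagents that add atoms: none
Why: Catalytic hydrogenolysis of the four benzyl aryl ethers over palladium on carbon, to which the diarylmethine C–H and the three stereocentres are inert.

Step 15
Reactants: 27 the pentaphenol; 28 3-(4-methoxyphenyl)propanenitrile
Product: 30 1-{3-[(1R,2R,3S)-1,4-bis(4-hydroxyphenyl)-2,3-dimethylbutyl]-2,4,6-trihydroxyphenyl}-3-(4-methoxyphenyl)propan-1-one, via ketiminium chloride 29 (not isolated)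
Conditions: ZnCl2 (anhydrous), HCl (g), Et2O, 0 °C; then H2O, reflux
Reagents that add atoms: water, O
Why: Hoesch acylation, in which the HCl/ZnCl2-activated nitrile attacks the most nucleophilic ring (the phloroglucinol ring A, whose two free positions give the same product) to form a ketiminium salt that resists a second acylation and hydrolyses to the ketone, while the monophenol rings C and D should not C-acylate.

**Compound list**

1 | furfural | O=Cc1ccco1 | starting material
2 | 1-formyl-2,3,7-trioxabicyclo[2.2.1]hept-5-ene (furan endoperoxide, racemic, formed in the flask) | O=CC12C=CC(OO1)O2 | intermediate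
3 | 5-hydroxyfuran-2(5H)-one (racemic) | O=C1C=CC(O)O1 | intermediate
4 | (+)-menthol, (1S,2R,5S)-2-isopropyl-5-methylcyclohexan-1-ol | C[C@H]1CC[C@@H]([C@H](C1)O)C(C)C | starting material
5 | (5S)-5-{[(1S,2R,5S)-2-isopropyl-5-methylcyclohexyl]oxy}furan-2(5H)-one | O=C1C=C[C@@H](O[C@H]2C[C@@H](C)CC[C@@H]2C(C)C)O1 | intermediate
6 | 4-hydroxybenzaldehyde | O=Cc1ccc(O)cc1 | starting material
7 | propane-1,3-dithiol | SCCCS | starting material
8 | 2-(4-hydroxyphenyl)-1,3-dithiane | Oc1ccc(cc1)C1SCCCS1 | intermediate
9 | 2-[4-(triisopropylsilyloxy)phenyl]-1,3-dithiane | CC(C)[Si](Oc1ccc(cc1)C1SCCCS1)(C(C)C)C(C)C | intermediate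
10 | 4-(benzyloxy)benzyl alcohol | OCc1ccc(OCc2ccccc2)cc1 | starting material
11 | 4-(benzyloxy)benzyl bromide | BrCc1ccc(OCc2ccccc2)cc1 | intermediate
12 | 2-lithio-2-[4-(triisopropylsilyloxy)phenyl]-1,3-dithiane (formed in the flask) | [Li]C1(SCCCS1)c1ccc(O[Si](C(C)C)(C(C)C)C(C)C)cc1 | intermediate
13 | lithium (4S,5S)-5-[(1S,2R,5S)-menthyloxy]-4-{2-[4-(triisopropylsilyloxy)phenyl]-1,3-dithian-2-yl}-4,5-dihydrofuran-2-olate (formed in the flask) | [Li]OC1=C[C@H](C2(SCCCS2)c2ccc(O[Si](C(C)C)(C(C)C)C(C)C)cc2)[C@@H](O[C@H]2C[C@@H](C)CC[C@@H]2C(C)C)O1 | intermediate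
14 | (3S,4S,5S)-3-[4-(benzyloxy)benzyl]-5-{[(1S,2R,5S)-2-isopropyl-5-methylcyclohexyl]oxy}-4-{2-[4-(triisopropylsilyloxy)phenyl]-1,3-dithian-2-yl}dihydrofuran-2(3H)-one | O=C1O[C@H](O[C@H]2C[C@@H](C)CC[C@@H]2C(C)C)[C@@H](C2(SCCCS2)c2ccc(O[Si](C(C)C)(C(C)C)C(C)C)cc2)[C@@H]1Cc1ccc(OCc2ccccc2)cc1 | intermediate
15 | (2S,3S)-2-[4-(benzyloxy)benzyl]-3-{2-[4-(triisopropylsilyloxy)phenyl]-1,3-dithian-2-yl}butane-1,4-diol | C1(SCCCS1)(c1ccc(O[Si](C(C)C)(C(C)C)C(C)C)cc1)[C@H](CO)[C@@H](CO)Cc1ccc(OCc2ccccc2)cc1 | intermediate
16 | (2S,3S)-2-[4-(benzyloxy)benzyl]-3-{2-[4-(triisopropylsilyloxy)phenyl]-1,3-dithian-2-yl}butane-1,4-diyl dimethanesulfonate | C1(SCCCS1)(c1ccc(O[Si](C(C)C)(C(C)C)C(C)C)cc1)[C@H](COS(C)(=O)=O)[C@@H](COS(C)(=O)=O)Cc1ccc(OCc2ccccc2)cc1 | intermediate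
17 | 2-{(2R,3S)-4-[4-(benzyloxy)phenyl]-3-methylbutan-2-yl}-2-[4-(triisopropylsilyloxy)phenyl]-1,3-dithiane | C1(SCCCS1)(c1ccc(O[Si](C(C)C)(C(C)C)C(C)C)cc1)[C@H](C)[C@@H](C)Cc1ccc(OCc2ccccc2)cc1 | intermediate
18 | (2R,3S)-4-[4-(benzyloxy)phenyl]-2,3-dimethyl-1-[4-(triisopropylsilyloxy)phenyl]butan-1-one | O=C(c1ccc(O[Si](C(C)C)(C(C)C)C(C)C)cc1)[C@H](C)[C@@H](C)Cc1ccc(OCc2ccccc2)cc1 | intermediate
19 | 1,3,5-tris(benzyloxy)benzene | c1(OCc2ccccc2)cc(OCc2ccccc2)cc(OCc2ccccc2)c1 | starting material
20 | 2-bromo-1,3,5-tris(benzyloxy)benzene | Brc1c(OCc2ccccc2)cc(OCc2ccccc2)cc1OCc1ccccc1 | intermediate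
21 | 2,4,6-tris(benzyloxy)phenyllithium (formed in the flask) | [Li]c1c(OCc2ccccc2)cc(OCc2ccccc2)cc1OCc1ccccc1 | intermediate
22 | dichloro[2,4,6-tris(benzyloxy)phenyl]cerium (formed in the flask) | Cl[Ce](Cl)c1c(OCc2ccccc2)cc(OCc2ccccc2)cc1OCc1ccccc1 | intermediate
23 | (2R,3S)-4-[4-(benzyloxy)phenyl]-2,3-dimethyl-1-[2,4,6-tris(benzyloxy)phenyl]-1-[4-(triisopropylsilyloxy)phenyl]butan-1-ol (both C1 epimers) | OC(c1ccc(O[Si](C(C)C)(C(C)C)C(C)C)cc1)(c1c(OCc2ccccc2)cc(OCc2ccccc2)cc1OCc1ccccc1)[C@H](C)[C@@H](C)Cc1ccc(OCc2ccccc2)cc1 | intermediate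
24 | 4-{(2R,3S)-4-[4-(benzyloxy)phenyl]-1-hydroxy-2,3-dimethyl-1-[2,4,6-tris(benzyloxy)phenyl]butyl}phenol (both C1 epimers, present as the tetrabutylammonium phenoxide in the flask) | Oc1ccc(cc1)C(O)(c1c(OCc2ccccc2)cc(OCc2ccccc2)cc1OCc1ccccc1)[C@H](C)[C@@H](C)Cc1ccc(OCc2ccccc2)cc1 | intermediate
25 | 4-{(2R,3S)-4-[4-(benzyloxy)phenyl]-2,3-dimethyl-1-[2,4,6-tris(benzyloxy)phenyl]butylidene}cyclohexa-2,5-dien-1-one (formed in the flask) | O=C1C=CC(C=C1)=C(c1c(OCc2ccccc2)cc(OCc2ccccc2)cc1OCc1ccccc1)[C@H](C)[C@@H](C)Cc1ccc(OCc2ccccc2)cc1 | intermediate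
26 | 4-{(1R,2R,3S)-4-[4-(benzyloxy)phenyl]-2,3-dimethyl-1-[2,4,6-tris(benzyloxy)phenyl]butyl}phenol | c1(OCc2ccccc2)cc(OCc2ccccc2)cc(OCc2ccccc2)c1[C@@H](c1ccc(O)cc1)[C@H](C)[C@@H](C)Cc1ccc(OCc2ccccc2)cc1 | intermediate
27 | 2-[(1R,2R,3S)-1,4-bis(4-hydroxyphenyl)-2,3-dimethylbutyl]benzene-1,3,5-triol | Oc1cc(O)cc(O)c1[C@@H](c1ccc(O)cc1)[C@H](C)[C@@H](C)Cc1ccc(O)cc1 | intermediate
28 | 3-(4-methoxyphenyl)propanenitrile | N#CCCc1ccc(OC)cc1 | starting material
29 | 1-{3-[(1R,2R,3S)-1,4-bis(4-hydroxyphenyl)-2,3-dimethylbutyl]-2,4,6-trihydroxyphenyl}-3-(4-methoxyphenyl)propan-1-iminium chloride (formed in the flask) | COc1ccc(CCC(=[NH2+])c2c(O)cc(O)c([C@@H](c3ccc(O)cc3)[C@H](C)[C@@H](C)Cc3ccc(O)cc3)c2O)cc1.[Cl-] | intermediate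
30 | 1-{3-[(1R,2R,3S)-1,4-bis(4-hydroxyphenyl)-2,3-dimethylbutyl]-2,4,6-trihydroxyphenyl}-3-(4-methoxyphenyl)propan-1-one (CNP0193401.1) | COc1ccc(CCC(=O)c2c(O)cc(O)c([C@@H](c3ccc(O)cc3)[C@H](C)[C@@H](C)Cc3ccc(O)cc3)c2O)cc1 | target

**Step count and risks**

Total step count: 15. Longest linear sequence: 11 steps (steps 1, 2, 6–10, 12–15 from furfural; equally steps 3, 4, 6–10, 12–15 from 4-hydroxybenzaldehyde).

The three steps most likely to fail:

1. Step 13. The hydride may discriminate poorly between the two faces of the quinone methide, because the C2 methyl and the C3 branch differ only moderately in size. The quinone methide may also tautomerise to the tetrasubstituted styrene before it is reduced, which would erase C2. The fallback sets out from 23 and replaces substrate control by catalyst control. The silyl ether is cleaved with TBAF at −20 °C and the phenol carbinol 24 is isolated after a buffered work-up. Compound 24 is then treated with a BINOL-derived chiral phosphoric acid (the enantiomer matched to the substrate) and a Hantzsch ester in CH2Cl2 at rt. The quinone methide 25 is generated inside the chiral ion pair and reduced by asymmetric 1,6-transfer hydrogenation, a known reaction of p-quinone methides formed in situ from p-hydroxybenzylic alcohols. The route is rejoined at 26; no compound outside the list arises.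

2. Step 12. The 2,6-disubstituted aryl nucleophile may fail to add to the hindered α-branched ketone, and enolisation would then erode the C2 configuration. The fallback sets out from 18 and forms the C1–ring A bond by electrophilic aromatic substitution. Ketone 18 is reduced with NaBH4 in MeOH to (2R,3S)-4-[4-(benzyloxy)phenyl]-2,3-dimethyl-1-[4-(triisopropylsilyloxy)phenyl]butan-1-ol F1. Its secondary benzylic cation (BF3·OEt2, CH2Cl2, −78 °C) alkylates an excess of 19 in a Friedel–Crafts reaction to give the silyl-protected diarylmethane F2 as a C1 epimer mixture. TBAF then gives the C1-epimeric phenol F3, and DDQ (dioxane, rt) dehydrogenates either epimer to the quinone methide. The route is rejoined at 25, which is reduced with NaBH4 as in step 13 to 26, so the C1 configuration of F2 and F3 is irrelevant.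

3. Step 15. Under the strongly acidic Hoesch conditions the phenols may be O-acylated through imidate formation, and acid-induced ionisation of the C1–ring A bond may cause epimerisation or cleavage. The fallback sets out from 26 and acylates before the phenols are freed. Friedel–Crafts acylation of the tri-O-benzylated ring A with purchased 3-(4-methoxyphenyl)propanoyl chloride (SnCl4, CH2Cl2, −40 °C) should give 1-{2,4,6-tris(benzyloxy)-3-[(1R,2R,3S)-4-[4-(benzyloxy)phenyl]-1-(4-hydroxyphenyl)-2,3-dimethylbutyl]phenyl}-3-(4-methoxyphenyl)propan-1-one F4. A benzyl ether lost ortho to the new carbonyl is of no consequence. Hydrogenolysis (H2, 10% Pd/C, EtOAc/MeOH) then removes the benzyl groups while the aryl ketone survives, and the route is rejoined at 30.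

**Further compounds**

F0 | step 13 | none | none
F1 | step 12 | (2R,3S)-4-[4-(benzyloxy)phenyl]-2,3-dimethyl-1-[4-(triisopropylsilyloxy)phenyl]butan-1-ol (both C1 epimers) | OC(c1ccc(O[Si](C(C)C)(C(C)C)C(C)C)cc1)[C@H](C)[C@@H](C)Cc1ccc(OCc2ccccc2)cc1
F2 | step 12 | {4-[(2R,3S)-4-[4-(benzyloxy)phenyl]-2,3-dimethyl-1-[2,4,6-tris(benzyloxy)phenyl]butyl]phenoxy}triisopropylsilane (both C1 epimers) | c1(OCc2ccccc2)cc(OCc2ccccc2)cc(OCc2ccccc2)c1C(c1ccc(O[Si](C(C)C)(C(C)C)C(C)C)cc1)[C@H](C)[C@@H](C)Cc1ccc(OCc2ccccc2)cc1
F3 | step 12 | 4-{(2R,3S)-4-[4-(benzyloxy)phenyl]-2,3-dimethyl-1-[2,4,6-tris(benzyloxy)phenyl]butyl}phenol (both C1 epimers) | c1(OCc2ccccc2)cc(OCc2ccccc2)cc(OCc2ccccc2)c1C(c1ccc(O)cc1)[C@H](C)[C@@H](C)Cc1ccc(OCc2ccccc2)cc1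
F4 | step 15 | 1-{2,4,6-tris(benzyloxy)-3-[(1R,2R,3S)-4-[4-(benzyloxy)phenyl]-1-(4-hydroxyphenyl)-2,3-dimethylbutyl]phenyl}-3-(4-methoxyphenyl)propan-1-one | COc1ccc(CCC(=O)c2c(OCc3ccccc3)cc(OCc3ccccc3)c([C@@H](c3ccc(O)cc3)[C@H](C)[C@@H](C)Cc3ccc(OCc4ccccc4)cc3)c2OCc2ccccc2)cc1
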